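The route rests on making the benzene ring of the C6-linked flavan last. In that ring the three oxygen-bearing carbons (C5, C7, C8a) sit between C4a, C6 and C8 in a 1,3,5-arrangement, the pattern that a cyclobutenone–alkoxyalkyne benzannulation produces. One thermal operation forms C4a–C5, C6–C7 and C7–C8, closes the arene, and leaves C5 as its methyl ether, C7 as a free phenol and the CH2 bridge on C6. Its precursors are a cyclobutenone fused to the finished (2S)-2-phenyldihydropyran, which supplies O1, C8a, C4a, C8 and C7, and a methoxyalkyne hung through CH2 on C8 of the complete 7-O-benzyl (2S)-flavan.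

Key step: step 17

Remark: both enantiomers of 3-chloro-1-phenylpropan-1-ol, ethoxyacetylene, chloroacetaldehyde dimethyl acetal and 2,6-dihydroxy-4-methoxybenzaldehyde are taken as purchasable; the (S)-chlorohydrin feeds the cyclobutenone (ring closure with retention), the (R)-chlorohydrin the C8-linked flavan (ring closure with inversion).

**Cyclobutenone partner**

Step 1
Reactants: 1 (S)-3-chloro-1-phenylpropan-1-ol
Product: 2 (S)-tert-butyl(3-chloro-1-phenylpropoxy)dimethylsilane
Conditions: TBSCl, imidazole, DMF, 0 °C to rt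
Reagents that add atoms: tert-butyldimethylsilyl chloride, CC(C)(C)[Si](C)(C)Cl
Why: Imidazole-promoted silyl ether formation masks the secondary alcohol for the organolithium and ketene steps without touching the stereocentre.

Step 2
Reactants: 2 (S)-tert-butyl(3-chloro-1-phenylpropoxy)dimethylsilane
Product: 3 (S)-tert-butyl(3-iodo-1-phenylpropoxy)dimethylsilane
Conditions: NaI, acetone, reflux
Reagents that add atoms: sodium iodide, [Na+].[I-]
Why: Finkelstein halide exchange at the primary carbon gives the iodide needed for acetylide alkylation, and the carbinol centre is not involved.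

Step 3
Reactants: 3 (S)-tert-butyl(3-iodo-1-phenylpropoxy)dimethylsilane; 4 ethoxyacetylene
Product: 6 (S)-tert-butyl[(5-ethoxy-1-phenylpent-4-yn-1-yl)oxy]dimethylsilane, via lithium ethoxyacetylide 5 (not isolated)
Conditions: 4, n-BuLi, THF, −78 °C; then 3, DMPU, −78 °C to rt
Reagents that add atoms: none
Why: SN2 alkylation of a lithium alkoxyacetylide by a primary iodide in a dipolar cosolvent is the standard entry to 1-alkoxy-1-alkynes.

Step 4
Reactants: 6 (S)-tert-butyl[(5-ethoxy-1-phenylpent-4-yn-1-yl)oxy]dimethylsilane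
Product: 7 3-ethoxy-2-[(3S)-3-(tert-butyldimethylsilyloxy)-3-phenylpropyl]cyclobut-2-en-1-one
Conditions: ketene (gas stream from acetone pyrolysis), CH2Cl2, −20 to 0 °C
Reagents that add atoms: ketene, C=C=O
Why: In the thermal ketene–ynol ether [2+2] cycloaddition the alkyne carbon remote from oxygen bonds to the ketene carbonyl carbon, which gives the 2-alkyl-3-ethoxycyclobutenone as a single regioisomer.

Step 5
Reactants: 7 3-ethoxy-2-[(3S)-3-(tert-butyldimethylsilyloxy)-3-phenylpropyl]cyclobut-2-en-1-one
Product: 9 (3S)-3-phenyl-2-oxabicyclo[4.2.0]oct-1(6)-en-7-one, via hydroxy cyclobutenone 8 (not isolated)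
Conditions: HF·pyridine, pyridine, THF, 0 °C to rt; then PPTS (cat.), toluene, 5 Å MS, 50 °C
Reagents that add atoms: none
Why: Fluoride desilylation followed by acid-catalysed intramolecular alkoxy exchange at the vinylogous ester (addition–elimination at C3, six-membered ring, ethanol taken up by the sieves) closes the dihydropyran, and because the benzylic C–O bond is never broken the (S) centre is carried over with retention.

**Alkyne partner**

Step 6
Reactants: 10 (R)-3-chloro-1-phenylpropan-1-ol
Product: 11 (R)-tert-butyl(3-chloro-1-phenylpropoxy)dimethylsilane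
Conditions: TBSCl, imidazole, DMF, 0 °C to rt
Reagents that add atoms: tert-butyldimethylsilyl chloride, CC(C)(C)[Si](C)(C)Cl
Why: Silyl ether formation protects the alcohol for zinc insertion and cross-coupling and leaves the stereocentre unchanged.

Step 7
Reactants: 11 (R)-tert-butyl(3-chloro-1-phenylpropoxy)dimethylsilane
Product: 12 (R)-tert-butyl(3-iodo-1-phenylpropoxy)dimethylsilane
Conditions: NaI, acetone, reflux
Reagents that add atoms: sodium iodide, [Na+].[I-]
Why: Finkelstein exchange provides the primary iodide that inserts zinc readily.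

Step 8
Reactants: 13 2,6-dihydroxy-4-methoxybenzaldehyde
Product: 14 2,6-dihydroxy-3-iodo-4-methoxybenzaldehyde
Conditions: NIS (1.0 equiv), DMF, 0 °C
Reagents that add atoms: N-iodosuccinimide, O=C1CCC(=O)N1I
Why: Electrophilic aromatic iodination of the symmetric ring can only occur at the two equivalent positions between OH and OMe, so one equivalent of NIS fixes the site of the later C4–C4a bond without a regiochemical choice.

Step 9
Reactants: 14 2,6-dihydroxy-3-iodo-4-methoxybenzaldehyde
Product: 15 2,6-bis(tert-butyldimethylsilyloxy)-3-iodo-4-methoxybenzaldehyde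
Conditions: TBSOTf, 2,6-lutidine, CH2Cl2, 0 °C
Reagents that add atoms: tert-butyldimethylsilyl trifluoromethanesulfonate, CC(C)(C)[Si](C)(C)OS(=O)(=O)C(F)(F)F
Why: Silyl triflate with a hindered base silylates both phenols, the crowded one included, so that they cannot protonate the organozinc reagent.

Step 10
Reactants: 12 (R)-tert-butyl(3-iodo-1-phenylpropoxy)dimethylsilane; 15 2,6-bis(tert-butyldimethylsilyloxy)-3-iodo-4-methoxybenzaldehyde
Product: 17 2,6-bis(tert-butyldimethylsilyloxy)-3-[(3R)-3-(tert-butyldimethylsilyloxy)-3-phenylpropyl]-4-methoxybenzaldehyde, via alkylzinc iodide 16 (not isolated)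
Conditions: 12, Zn dust, LiCl, THF, 40 °C; then 15, Pd(OAc)2 (cat.), SPhos (cat.), THF, 50 °C
Reagents that add atoms: none
Why: Zinc insertion into the primary iodide and Negishi sp3–sp2 cross-coupling under a bulky biarylphosphine joins the chiral three-carbon chain to the hindered aryl iodide, tolerates the aldehyde and leaves the remote stereocentre untouched.

Step 11
Reactants: 17 2,6-bis(tert-butyldimethylsilyloxy)-3-[(3R)-3-(tert-butyldimethylsilyloxy)-3-phenylpropyl]-4-methoxybenzaldehyde
Product: 18 2,6-dihydroxy-3-[(3R)-3-hydroxy-3-phenylpropyl]-4-methoxybenzaldehyde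
Conditions: TBAF, AcOH, THF, 0 °C to rt
Reagents that add atoms: none
Why: Buffered fluoride desilylation removes the two aryl and the one alkyl silyl ether in one operation under conditions too mild to ionise the benzylic alcohol.

Step 12
Reactants: 18 2,6-dihydroxy-3-[(3R)-3-hydroxy-3-phenylpropyl]-4-methoxybenzaldehyde
Product: 19 (2S)-7-hydroxy-5-methoxy-2-phenylchromane-8-carbaldehyde
Conditions: PPh3, DIAD, THF (dilute), 0 °C to rt
Reagents that add atoms: none
Why: In the intramolecular Mitsunobu etherification the phenol next to the chain displaces the activated benzylic oxygen in a six-membered SN2 closure with inversion, turning the (R)-carbinol into C2 (S) of the flavan, while the second phenol cannot reach.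

Step 13
Reactants: 19 (2S)-7-hydroxy-5-methoxy-2-phenylchromane-8-carbaldehyde
Product: 20 (2S)-7-benzyloxy-5-methoxy-2-phenylchromane-8-carbaldehyde
Conditions: BnBr, K2CO3, DMF, 50 °C
Reagents that add atoms: benzyl bromide, BrCc1ccccc1
Why: Williamson etherification of the one remaining phenol installs the benzyl group that protects C7–OH from the ynol ether and the vinylketene.

Step 14
Reactants: 20 (2S)-7-benzyloxy-5-methoxy-2-phenylchromane-8-carbaldehyde
Product: 21 [(2S)-7-benzyloxy-5-methoxy-2-phenylchroman-8-yl]methanol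
Conditions: NaBH4, MeOH/THF, 0 °C
Reagents that add atoms: none
Why: Borohydride reduction of the aryl aldehyde gives the benzylic alcohol and affects neither the ethers nor C2.

Step 15
Reactants: 22 chloroacetaldehyde dimethyl acetal
Product: 24 methoxyacetylene, via sodium methoxyacetylide 23 (not isolated)
Conditions: NaNH2 (3 equiv), liquid NH3, −33 °C; then saturated aqueous NaCl, −70 °C to rt, distilled into cold THF
Reagents that add atoms: none
Why: Successive amide-induced eliminations of HCl and methanol from the α-chloro acetal give the sodium alkoxyacetylide, which is protonated and distilled as the volatile ynol ether (β-elimination route to 1-alkoxyalkynes).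

Step 16
Reactants: 21 [(2S)-7-benzyloxy-5-methoxy-2-phenylchroman-8-yl]methanol; 24 methoxyacetylene
Product: 27 (2S)-7-benzyloxy-5-methoxy-8-(3-methoxyprop-2-yn-1-yl)-2-phenylchromane, via benzylic chloride 25 (not isolated), via lithium methoxyacetylide 26 (not isolated)
Conditions: 21, 1-chloro-N,N,2-trimethylprop-1-enylamine, CH2Cl2, 0 °C, solvent changed to THF; 24, n-BuLi, THF, −78 °C; combined, DMPU, −78 to 0 °C
Reagents that add atoms: none
Why: The α-chloroenamine converts the very electron-rich benzylic alcohol into its chloride under neutral conditions, and SN2 alkylation of the lithium alkoxyacetylide consumes the chloride at once, before it can ionise and self-condense.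

**Union and end game**

Step 17
Reactants: 9 (3S)-3-phenyl-2-oxabicyclo[4.2.0]oct-1(6)-en-7-one; 27 (2S)-7-benzyloxy-5-methoxy-8-(3-methoxyprop-2-yn-1-yl)-2-phenylchromane
Product: 28 (2S)-6-{[(2S)-7-benzyloxy-5-methoxy-2-phenylchroman-8-yl]methyl}-5-methoxy-2-phenylchroman-7-ol
Conditions: 9 (1.5 equiv), toluene, 110–130 °C, sealed tube; then KOH, MeOH, 50 °C
Reagents that add atoms: none
Why: Heating opens 9 by four-electron electrocyclic ring opening to a vinylketene, whose ketene C=C adds to the triple bond of 27 in a [2+2] cycloaddition with the alkyne carbon remote from OMe bonding to the ketene carbonyl carbon; the resulting 4-vinylcyclobutenone opens again to a dienylketene, which cyclises and tautomerises to the phenol. The closest known reaction is the Danheiser benzannulation of cyclobutenones with alkoxyalkynes to resorcinol monoethers. The benzene ring is closed by thermal six-electron disrotatory electrocyclisation of the dienylketene, which forms C7–C8 after C6–C7 and C4a–C5 have been made in the cycloaddition. No stereocentre is created, and both C2 centres are remote from the reacting atoms. The one selectivity needed is the orientation of the ketene–alkyne cycloaddition, secured by the polarisation of the ynol ether (nucleophilic at the carbon that carries the CH2 bridge), which places the bridge on C6 between C5–OMe and C7–OH; the excess of 9 and the basic methanolysis return any product phenol that the vinylketene has O-acylated.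

Step 18
Reactants: 28 (2S)-6-{[(2S)-7-benzyloxy-5-methoxy-2-phenylchroman-8-yl]methyl}-5-methoxy-2-phenylchroman-7-ol
Product: 29 (2S)-6-{[(2S)-7-hydroxy-5-methoxy-2-phenylchroman-8-yl]methyl}-5-methoxy-2-phenylchroman-7-ol
Conditions: H2 (1 atm), Pd/C, EtOAc/MeOH, rt
Reagents that add atoms: none
Why: Catalytic hydrogenolysis cleaves the single O-benzyl ether under neutral conditions that are routinely used on benzylated flavans without opening the cyclic C2–O1 bond, provided the reaction is stopped after one equivalent of hydrogen.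

**Compound list**

1 | (S)-3-chloro-1-phenylpropan-1-ol | O[C@@H](CCCl)c1ccccc1 | starting material
2 | (S)-tert-butyl(3-chloro-1-phenylpropoxy)dimethylsilane | CC(C)(C)[Si](C)(C)O[C@@H](CCCl)c1ccccc1 | intermediate
3 | (S)-tert-butyl(3-iodo-1-phenylpropoxy)dimethylsilane | CC(C)(C)[Si](C)(C)O[C@@H](CCI)c1ccccc1 | intermediate
4 | ethoxyacetylene | CCOC#C | starting material
5 | lithium ethoxyacetylide | CCOC#C[Li] | intermediate (not isolated)
6 | (S)-tert-butyl[(5-ethoxy-1-phenylpent-4-yn-1-yl)oxy]dimethylsilane | CC(C)(C)[Si](C)(C)O[C@@H](CCC#COCC)c1ccccc1 | intermediate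
7 | 3-ethoxy-2-[(3S)-3-(tert-butyldimethylsilyloxy)-3-phenylpropyl]cyclobut-2-en-1-one | CC(C)(C)[Si](C)(C)O[C@@H](CCC1=C(OCC)CC1=O)c1ccccc1 | intermediate
8 | 3-ethoxy-2-[(3S)-3-hydroxy-3-phenylpropyl]cyclobut-2-en-1-one | O[C@@H](CCC1=C(OCC)CC1=O)c1ccccc1 | intermediate (not isolated)
9 | (3S)-3-phenyl-2-oxabicyclo[4.2.0]oct-1(6)-en-7-one | O=C1CC2=C1CC[C@@H](c1ccccc1)O2 | intermediate
10 | (R)-3-chloro-1-phenylpropan-1-ol | O[C@H](CCCl)c1ccccc1 | starting material
11 | (R)-tert-butyl(3-chloro-1-phenylpropoxy)dimethylsilane | CC(C)(C)[Si](C)(C)O[C@H](CCCl)c1ccccc1 | intermediate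
12 | (R)-tert-butyl(3-iodo-1-phenylpropoxy)dimethylsilane | CC(C)(C)[Si](C)(C)O[C@H](CCI)c1ccccc1 | intermediate
13 | 2,6-dihydroxy-4-methoxybenzaldehyde | COc1cc(O)c(C=O)c(O)c1 | starting material
14 | 2,6-dihydroxy-3-iodo-4-methoxybenzaldehyde | COc1cc(O)c(C=O)c(O)c1I | intermediate
15 | 2,6-bis(tert-butyldimethylsilyloxy)-3-iodo-4-methoxybenzaldehyde | COc1cc(O[Si](C)(C)C(C)(C)C)c(C=O)c(O[Si](C)(C)C(C)(C)C)c1I | intermediate
16 | [(3R)-3-(tert-butyldimethylsilyloxy)-3-phenylpropyl]zinc iodide | CC(C)(C)[Si](C)(C)O[C@H](CC[Zn]I)c1ccccc1 | intermediate (not isolated)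
17 | 2,6-bis(tert-butyldimethylsilyloxy)-3-[(3R)-3-(tert-butyldimethylsilyloxy)-3-phenylpropyl]-4-methoxybenzaldehyde | CC(C)(C)[Si](C)(C)O[C@H](CCc1c(OC)cc(O[Si](C)(C)C(C)(C)C)c(C=O)c1O[Si](C)(C)C(C)(C)C)c1ccccc1 | intermediate
18 | 2,6-dihydroxy-3-[(3R)-3-hydroxy-3-phenylpropyl]-4-methoxybenzaldehyde | O[C@H](CCc1c(OC)cc(O)c(C=O)c1O)c1ccccc1 | intermediate
19 | (2S)-7-hydroxy-5-methoxy-2-phenylchromane-8-carbaldehyde | COc1cc(O)c(C=O)c2c1CC[C@@H](c1ccccc1)O2 | intermediate
20 | (2S)-7-benzyloxy-5-methoxy-2-phenylchromane-8-carbaldehyde | COc1cc(OCc3ccccc3)c(C=O)c2c1CC[C@@H](c1ccccc1)O2 | intermediate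
21 | [(2S)-7-benzyloxy-5-methoxy-2-phenylchroman-8-yl]methanol | COc1cc(OCc3ccccc3)c(CO)c2c1CC[C@@H](c1ccccc1)O2 | intermediate
22 | chloroacetaldehyde dimethyl acetal | COC(CCl)OC | starting material
23 | sodium methoxyacetylide | [Na+].[C-]#COC | intermediate (not isolated)
24 | methoxyacetylene | COC#C | intermediate
25 | (2S)-7-benzyloxy-8-(chloromethyl)-5-methoxy-2-phenylchromane | COc1cc(OCc3ccccc3)c(CCl)c2c1CC[C@@H](c1ccccc1)O2 | intermediate (not isolated)
26 | lithium methoxyacetylide | COC#C[Li] | intermediate (not isolated)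
27 | (2S)-7-benzyloxy-5-methoxy-8-(3-methoxyprop-2-yn-1-yl)-2-phenylchromane | COc1cc(OCc3ccccc3)c(CC#COC)c2c1CC[C@@H](c1ccccc1)O2 | intermediate
28 | (2S)-6-{[(2S)-7-benzyloxy-5-methoxy-2-phenylchroman-8-yl]methyl}-5-methoxy-2-phenylchroman-7-ol | COc1cc(OCc5ccccc5)c(Cc2c(O)cc3c(c2OC)CC[C@@H](c2ccccc2)O3)c2c1CC[C@@H](c1ccccc1)O2 | intermediate
29 | (2S)-6-{[(2S)-7-hydroxy-5-methoxy-2-phenylchroman-8-yl]methyl}-5-methoxy-2-phenylchroman-7-ol (CNP0178097.1) | COc1cc(O)c(Cc2c(O)cc3c(c2OC)CC[C@@H](c2ccccc2)O3)c2c1CC[C@@H](c1ccccc1)O2 | target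

**Step count and risks**

Total step count: 18. Longest linear sequence: 10 steps (steps 6, 7, 10, 11, 12, 13, 14, 16, 17, 18).

Steps most likely to fail:

1. Step 17. The vinylogous-ester stabilisation of the ring-fused alkoxycyclobutenone may slow its electrocyclic opening so much that, at the temperature required, the ynol ether oligomerises or the vinylketene dimerises before the cycloaddition. The fallback sets out from 19 and 21 and returns at 28. Alcohol 21 is added slowly to an excess of 19 with catalytic Sc(OTf)3 in CH2Cl2. The formyl group of 19 blocks C8, so the benzylic cation from 21 can only bond to C6 (Friedel–Crafts benzylation), and the slow addition suppresses attack on the free C6 of 21 itself. This gives (2S)-6-{[(2S)-7-benzyloxy-5-methoxy-2-phenylchroman-8-yl]methyl}-7-hydroxy-5-methoxy-2-phenylchromane-8-carbaldehyde F1. Pinnick oxidation (NaClO2, NaH2PO4, 2-methyl-2-butene) then gives the corresponding 8-carboxylic acid F2, and thermal protodecarboxylation of this 2-hydroxy-4,6-dialkoxybenzoic acid in hot DMF gives 28.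

2. Step 16. The trialkoxybenzylic chloride may ionise and alkylate the free C6 position of a second molecule faster than the acetylide displaces chloride, and the product may isomerise to the allenyl ether under the basic conditions. The fallback sets out from 21 and 26 and returns at 27. Condensation of 21 with 1H-benzotriazole (TsOH cat., toluene, 4 Å MS) gives the bench-stable benzyl cation equivalent 1-{[(2S)-7-benzyloxy-5-methoxy-2-phenylchroman-8-yl]methyl}-1H-benzotriazole F3. Transmetalation of 26 with ZnCl2 gives (methoxyethynyl)zinc chloride F4, which displaces benzotriazole from F3 in THF/toluene through the zinc-assisted ion pair and gives 27.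

3. Step 10. Oxidative addition into the doubly ortho-oxygenated, silyl-crowded aryl iodide may be slow, so that proto-deiodination and β-hydride elimination from the alkylpalladium intermediate compete. The fallback sets out from 15 and returns at 17. Commercial (R)-1-phenylprop-2-yn-1-ol is silylated (TBSCl, imidazole) to (R)-tert-butyldimethyl[(1-phenylprop-2-yn-1-yl)oxy]silane F5. Sonogashira coupling of F5 with 15 (PdCl2(PPh3)2, CuI, Et3N) gives 2,6-bis(tert-butyldimethylsilyloxy)-3-[(3S)-3-(tert-butyldimethylsilyloxy)-3-phenylprop-1-yn-1-yl]-4-methoxybenzaldehyde F6; the descriptor changes only because the arylalkynyl group outranks phenyl. Hydrogenation of the triple bond (H2, Pd/C, EtOAc) gives 17.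

Further compounds
F1 | step 17 | (2S)-6-{[(2S)-7-benzyloxy-5-methoxy-2-phenylchroman-8-yl]methyl}-7-hydroxy-5-methoxy-2-phenylchromane-8-carbaldehyde | COc1cc(OCc5ccccc5)c(Cc2c(O)c(C=O)c3c(c2OC)CC[C@@H](c2ccccc2)O3)c2c1CC[C@@H](c1ccccc1)O2
F2 | step 17 | (2S)-6-{[(2S)-7-benzyloxy-5-methoxy-2-phenylchroman-8-yl]methyl}-7-hydroxy-5-methoxy-2-phenylchromane-8-carboxylic acid | COc1cc(OCc5ccccc5)c(Cc2c(O)c(C(=O)O)c3c(c2OC)CC[C@@H](c2ccccc2)O3)c2c1CC[C@@H](c1ccccc1)O2
F3 | step 16 | 1-{[(2S)-7-benzyloxy-5-methoxy-2-phenylchroman-8-yl]methyl}-1H-benzotriazole | COc1cc(OCc3ccccc3)c(Cn3nnc4ccccc43)c2c1CC[C@@H](c1ccccc1)O2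
F4 | step 16 | (methoxyethynyl)zinc chloride | COC#C[Zn]Cl
F5 | step 10 | (R)-tert-butyldimethyl[(1-phenylprop-2-yn-1-yl)oxy]silane | C#C[C@@H](O[Si](C)(C)C(C)(C)C)c1ccccc1
F6 | step 10 | 2,6-bis(tert-butyldimethylsilyloxy)-3-[(3S)-3-(tert-butyldimethylsilyloxy)-3-phenylprop-1-yn-1-yl]-4-methoxybenzaldehyde | COc1cc(O[Si](C)(C)C(C)(C)C)c(C=O)c(O[Si](C)(C)C(C)(C)C)c1C#C[C@@H](O[Si](C)(C)C(C)(C)C)c1ccccc1
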